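The D charged stays accounted for: what has left it stands as product, so E, L and Q read together tell how far a run has gone, unless something unread takes D as well. You ask for a quick number, and your hunch is that the share of E, the selectivity, barely moves from flask to flask.

common to all: D 0.27 M

| run | J | temperature | remark | time |
|---|---|---|---|---|
| Tuesday's | 0.013 M | 35 °C | run made earlier |  |
| Thursday's | 0.020 M | 60 °C | run made earlier |  |
| south-east | 0.0270 M | 60 °C |  | 10 min |
| north-west | 0.0270 M | 80 °C |  | 10 min |
| west | 0.0270 M | 40 °C |  | 10 min |

| run | time / min | E / % | L / % | Q / % |
|---|---|---|---|---|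
| Tuesday's | 5.00 | 1 | 0 | 0 |
| Tuesday's | 8.00 | 7 | 0 | 1 |
| Tuesday's | 15.0 | 5 | 2 | 0 |
| Tuesday's | 20.0 | 7 | 1 | 0 |
| Thursday's | 1.33 | 11 | 4 | 0 |
| Thursday's | 2.50 | 16 | 2 | 1 |
| Thursday's | 4.00 | 21 | 4 | 0 |
| Thursday's | 5.00 | 28 | 6 | 0 |
| Thursday's | 6.00 | 32 | 5 | 0 |

(readings scatter by 1.5 percentage points)

- the flask with the highest share of E in all that became E or L or Q ("all alike" if they lie within 1.5 percentage points) (south-east / north-west / west / all alike)
- share of E in all that became E or L or Q, south-east
- share of E in all that became E or L or Q, north-west
- share of E in all that became E or L or Q, west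



Thursday's readings pool to a share of 83.1 %, and L keeps pace with E, so both look like parallel products of D. Thursday's Q readings lie between 0 % and 1 % against a scatter of 1.5 percentage points, so the runs say little about any loss of E to Q.

What I need is how far each flask goes beyond the readings. Thursday's last reading has 37.0 % of the D as E, L and Q at 6.00 min, so its read turnover time, the time in which the part of the D not read as E, L or Q falls by a factor e if that fall is first-order, is 13.0 min. This is a time of the read products, not of D itself: anything unread that takes D would make D's own time shorter. Tuesday's last reading, rough with so little product, gives 240 min, a factor of 18.5 between 35 °C and 60 °C. Taking the logarithm of this time as straight in temperature, north-west has 1.26 min and west 134 min.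

Counted in read turnover times, Thursday's readings reach 0.462, south-east asks 0.770, west 0.0747 and north-west 7.94. So north-west lies far outside the readings, and any slow loss of E has far longer to show there. I commit to about 83.1 % for south-east and west, and to a lower north-west, by an amount these runs do not give.

The forecast has 83 % for south-east, 80 % for north-west, 84 % for west, and names west, adding: “Any side path or follow-on loss of E could then appear.” The flasks give 82.4 % in south-east, 56.2 % in north-west and 88.3 % in west, so west stands highest.

    E → Q (k = 6.60 × 10⁻⁵ /s, Ea = 113 kJ/mol)
    D → L (k = 2.60 × 10⁻⁴ /s, Ea = 115 kJ/mol)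
    D + J → X (k = 0.0770 /M/s, Ea = 51.0 kJ/mol)
    D → E (k = 0.00140 /s, Ea = 100 kJ/mol)
    2 D → G (k = 4.40 × 10⁻⁴ /M/s, Ea = 80.0 kJ/mol)
    (constants at 60 °C)

In north-west the read turnover time of 1.26 min is shorter than the 10 min of the run: D stands at 1.33 % by 5.00 min and at 0.0220 % at the end, while over that second stretch E falls from 58.3 % to 48.6 % and Q rises from 9.80 % to 20.5 %. The neighbour flask, a repeat of south-east at 85 °C, has a read turnover time of 0.703 min by the same rule, and at its reading D stands at 0 %, E at 36.4 % and Q at 32.2 %, a share of 41.8 %.

(All runs are calculated with made-up constants; scatter was added.)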